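**Plan**

Ring numbering used throughout: C1 (CHOH), C2 (CMe2), C3 (CH bearing the side chain), C4 (C=CH2), C5 and C6 (ring CH2).
- Retrosynthetic cuts, in order: the aryl O–CH2 ether bond; C1–OH back to C1=O; the ring bond C4–C5; C5 and C6 off the C1 carbonyl carbon (cyclopropanol back to ester); C2–C3; the side chain back to geraniol.
- Enabling feature: C4 (methylidene carbon) and C1 (oxygen-bearing carbon) are joined by the C5–C6 ethano bridge, so at the ketone level the ring is a γ,δ-unsaturated ketone with C5 as the β-carbon of C1=O. A cyclopropanol on C1 (temporary ring) releases exactly a C5 radical, quaternary C2 leaves no second α-position, and a vinyl group on C3 supplies C4 and the methylidene carbon.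
- Forward order: the acyclic chain first (geraniol → C6 aldehyde → allylic carbonate → C2–C3 bond), then the cyclopropanol, then the single ring closure C4–C5, then C1 reduction, desilylation and aryl ether formation.
- Stereochemistry: C3 (S) comes from ligand-controlled iridium allylic alkylation; C1 (R) comes from hydride delivery to the ring ketone anti to the C3 chain (cis-1,3); the (E)-alkene is carried over from geraniol.

Key step: step 9

Assumption: in step 7 the (Ra,R,R) ligand is taken to give the (S) centre, as the usual facial model for this catalyst family predicts; if the sense proves opposite, the (Sa,S,S) ligand is used with nothing else changed.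

**Route**

Step 1
Reactants: 1 geraniol
Product: 2 tert-butyl{[(2E)-3,7-dimethylocta-2,6-dien-1-yl]oxy}diphenylsilane
Conditions: TBDPSCl, imidazole, CH2Cl2, 0 °C to rt
Reagents that add atoms: tert-butyl(chloro)diphenylsilane, CC(C)(C)[Si](Cl)(c1ccccc1)c1ccccc1
Why: Silylation of the primary allylic alcohol gives an ether that should survive the later acidic, hydride, Grignard and oxidative steps.

Step 2
Reactants: 2 geranyl silyl ether
Product: 3 tert-butyl{[(2E)-5-(3,3-dimethyloxiran-2-yl)-3-methylpent-2-en-1-yl]oxy}diphenylsilane (racemic at the oxirane carbon)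
Conditions: mCPBA (1.05 equiv), NaHCO3, CH2Cl2, −20 to 0 °C
Reagents that add atoms: 3-chloroperoxybenzoic acid, O=C(OO)c1cccc(Cl)c1
Why: Prilezhaev epoxidation should go to the more electron-rich 6,7-alkene, remote from the deactivating and bulky silyloxy group; the racemic epoxide centre is destroyed in step 3.

Step 3
Reactants: 3 epoxide
Product: 4 (4E)-6-[(tert-butyldiphenylsilyl)oxy]-4-methylhex-4-enal
Conditions: H5IO6 (1.1 equiv), THF–Et2O, 0 °C
Reagents that add atoms: none
Why: Periodic acid opens the trisubstituted epoxide and cleaves the resulting glycol in one flask (Malaprade-type cleavage), leaving the (E)-alkene untouched.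

Step 4
Reactants: 4 aldehyde; 5 triethyl phosphonoacetate
Product: 6 ethyl (2E,6E)-8-[(tert-butyldiphenylsilyl)oxy]-6-methylocta-2,6-dienoate
Conditions: NaH, THF, 0 °C to rt
Reagents that add atoms: none
Why: Horner–Wadsworth–Emmons olefination of an unhindered aldehyde with a stabilised phosphonate should give the (E)-enoate.

Step 5
Reactants: 6 enoate
Product: 7 (2E,6E)-8-[(tert-butyldiphenylsilyl)oxy]-6-methylocta-2,6-dien-1-ol
Conditions: i-Bu2AlH (2.2 equiv), CH2Cl2, −78 °C; aq. potassium sodium tartrate (KNaC4H4O6)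
Reagents that add atoms: none
Why: 1,2-Reduction of the enoate with i-Bu2AlH at low temperature gives the allylic alcohol without conjugate reduction.

Step 6
Reactants: 7 allylic alcohol
Product: 8 (2E,6E)-8-[(tert-butyldiphenylsilyl)oxy]-6-methylocta-2,6-dien-1-yl methyl carbonate
Conditions: ClCO2Me, pyridine, CH2Cl2, 0 °C
Reagents that add atoms: methyl chloroformate, COC(=O)Cl
Why: Acylation gives the carbonate leaving group, which on ionisation releases methoxide to unmask the silyl ketene acetal in step 7.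

Step 7
Reactants: 8 allylic carbonate; 9 methyl trimethylsilyl dimethylketene acetal
Product: 10 methyl (3S,6E)-8-[(tert-butyldiphenylsilyl)oxy]-3-ethenyl-2,2,6-trimethyloct-6-enoate
Conditions: [Ir(cod)Cl]2 (2 mol%), (Ra,R,R)-binaphthyl N,N-bis(1-phenylethyl)phosphoramidite (4 mol%), n-PrNH2 activation, THF, rt
Reagents that add atoms: none
Why: Iridium-catalysed asymmetric allylic alkylation with a silyl ketene acetal as ester enolate attacks the substituted allyl terminus, giving the branched product with quaternary C2 next to the new C3 centre, whose configuration is set by the chiral cyclometalated catalyst.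

Step 8
Reactants: 10 ester
Product: 11 1-[(3S,6E)-8-[(tert-butyldiphenylsilyl)oxy]-3-ethenyl-2,6-dimethyloct-6-en-2-yl]cyclopropan-1-ol
Conditions: EtMgBr (3 equiv, slow addition), Ti(OiPr)4 (0.5 equiv), THF, 0 °C to rt
Reagents that add atoms: ethylmagnesium bromide, CC[Mg]Br
Why: Kulinkovich cyclopropanation: the titanacyclopropane formed from EtMgBr and Ti(OiPr)4 adds twice to the ester carbonyl to give the 1-substituted cyclopropanol, with the silyl ether and alkenes as spectators.

Step 9
Reactants: 11 cyclopropanol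
Product: 14 (3S)-3-[(3E)-5-[(tert-butyldiphenylsilyl)oxy]-3-methylpent-3-en-1-yl]-2,2-dimethyl-4-methylidenecyclohexan-1-one, via β-keto alkyl radical 12 (not isolated), via cyclohexylmethyl radical 13 (not isolated)
Conditions: Mn(acac)3 (2.2 equiv), Cu(OAc)2 (10 mol%), degassed MeCN–AcOH (9:1), 0.01 M, 40 °C, slow addition of 11
Reagents that add atoms: none
Why: Proposed new method: trivalent manganese oxidises the cyclopropanol O–H and the strained ring opens (its two ring bonds are equivalent) to the primary β-keto radical 12, which adds to the internal carbon of the C3 vinyl group to make the C4–C5 bond, and divalent copper then captures the primary radical 13 and removes its only β-hydrogen (on C4) to leave the exocyclic methylidene and the C1 ketone. The closest known reaction type is the Mn(OAc)3/Cu(OAc)2 oxidative fragmentation–cyclisation of unsaturated cyclobutanols, together with manganese- or iron-mediated ring-opening cyclisation of cyclopropanols onto unactivated alkenes; what is new is the 6-exo closure of a cyclopropanol-derived radical with alkene-forming copper termination. The one ring is closed 6-exo-trig through a chair-like transition state in which the gem-dimethyl group at C2 favours the folded rotamer. No stereocentre is created, because the radical-adduct ring carbon becomes sp2 on elimination, and C3 keeps its configuration since it is not α to the ketone. The step needs ring closure to outrun copper oxidation of 12 (which would give the acyclic vinyl ketone) and to prefer exo over 7-endo attack: copper is therefore kept catalytic and re-oxidised by manganese, the internal vinyl carbon is unsubstituted, and the position of the new alkene is fixed because C4–H is the only β-hydrogen of 13.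

Step 10
Reactants: 14 ketone
Product: 15 (1R,3S)-3-[(3E)-5-[(tert-butyldiphenylsilyl)oxy]-3-methylpent-3-en-1-yl]-2,2-dimethyl-4-methylidenecyclohexan-1-ol
Conditions: NaBH4, MeOH, 0 °C
Reagents that add atoms: none
Why: Substrate-controlled hydride reduction: the small hydride should attack axially, on the face anti to the C3 chain, in the chair with the chain equatorial, giving the equatorial (1R) alcohol cis to the side chain.

Step 11
Reactants: 15 silyl ether
Product: 16 (1R,3S)-3-[(3E)-5-hydroxy-3-methylpent-3-en-1-yl]-2,2-dimethyl-4-methylidenecyclohexan-1-ol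
Conditions: Bu4NF, THF, 0 °C to rt
Reagents that add atoms: none
Why: Fluoride-mediated desilylation frees the primary allylic alcohol without touching the alkenes or the ring alcohol.

Step 12
Reactants: 16 diol; 17 isofraxidin (7-hydroxy-6,8-dimethoxy-2H-chromen-2-one)
Product: 18 7-{[(2E)-5-[(1S,3R)-3-hydroxy-2,2-dimethyl-6-methylidenecyclohexyl]-3-methylpent-2-en-1-yl]oxy}-6,8-dimethoxy-2H-chromen-2-one (CNP0306576.1)
Conditions: PPh3, DIAD, THF, 0 °C to rt
Reagents that add atoms: none
Why: Mitsunobu etherification of the acidic coumarin phenol should occur only at the primary allylic alcohol, because the secondary ring alcohol next to quaternary C2 is too hindered to be activated.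

**Compound list**

1 | geraniol, (2E)-3,7-dimethylocta-2,6-dien-1-ol | CC(C)=CCC/C(C)=C/CO | starting material
2 | tert-butyl{[(2E)-3,7-dimethylocta-2,6-dien-1-yl]oxy}diphenylsilane | CC(C)=CCC/C(C)=C/CO[Si](c1ccccc1)(c1ccccc1)C(C)(C)C | intermediate
3 | tert-butyl{[(2E)-5-(3,3-dimethyloxiran-2-yl)-3-methylpent-2-en-1-yl]oxy}diphenylsilane (racemic epoxide) | CC1(C)OC1CC/C(C)=C/CO[Si](c2ccccc2)(c2ccccc2)C(C)(C)C | intermediate
4 | (4E)-6-[(tert-butyldiphenylsilyl)oxy]-4-methylhex-4-enal | O=CCC/C(C)=C/CO[Si](c1ccccc1)(c1ccccc1)C(C)(C)C | intermediate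
5 | triethyl phosphonoacetate | CCOC(=O)CP(=O)(OCC)OCC | starting material
6 | ethyl (2E,6E)-8-[(tert-butyldiphenylsilyl)oxy]-6-methylocta-2,6-dienoate | CCOC(=O)/C=C/CC/C(C)=C/CO[Si](c1ccccc1)(c1ccccc1)C(C)(C)C | intermediate
7 | (2E,6E)-8-[(tert-butyldiphenylsilyl)oxy]-6-methylocta-2,6-dien-1-ol | OC/C=C/CC/C(C)=C/CO[Si](c1ccccc1)(c1ccccc1)C(C)(C)C | intermediate
8 | (2E,6E)-8-[(tert-butyldiphenylsilyl)oxy]-6-methylocta-2,6-dien-1-yl methyl carbonate | COC(=O)OC/C=C/CC/C(C)=C/CO[Si](c1ccccc1)(c1ccccc1)C(C)(C)C | intermediate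
9 | methyl trimethylsilyl dimethylketene acetal, [(1-methoxy-2-methylprop-1-en-1-yl)oxy]trimethylsilane | COC(O[Si](C)(C)C)=C(C)C | starting material
10 | methyl (3S,6E)-8-[(tert-butyldiphenylsilyl)oxy]-3-ethenyl-2,2,6-trimethyloct-6-enoate | COC(=O)C(C)(C)[C@H](C=C)CC/C(C)=C/CO[Si](c1ccccc1)(c1ccccc1)C(C)(C)C | intermediate
11 | 1-[(3S,6E)-8-[(tert-butyldiphenylsilyl)oxy]-3-ethenyl-2,6-dimethyloct-6-en-2-yl]cyclopropan-1-ol | OC1(CC1)C(C)(C)[C@H](C=C)CC/C(C)=C/CO[Si](c1ccccc1)(c1ccccc1)C(C)(C)C | intermediate
12 | (5S,8E)-10-[(tert-butyldiphenylsilyl)oxy]-5-ethenyl-4,4,8-trimethyl-3-oxodec-8-en-1-yl radical (not isolated) | [CH2]CC(=O)C(C)(C)[C@H](C=C)CC/C(C)=C/CO[Si](c1ccccc1)(c1ccccc1)C(C)(C)C | intermediate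
13 | {(2S)-2-[(3E)-5-[(tert-butyldiphenylsilyl)oxy]-3-methylpent-3-en-1-yl]-3,3-dimethyl-4-oxocyclohexyl}methyl radical (not isolated, both configurations at the ring carbon) | [CH2]C1CCC(=O)C(C)(C)[C@H]1CC/C(C)=C/CO[Si](c2ccccc2)(c2ccccc2)C(C)(C)C | intermediate
14 | (3S)-3-[(3E)-5-[(tert-butyldiphenylsilyl)oxy]-3-methylpent-3-en-1-yl]-2,2-dimethyl-4-methylidenecyclohexan-1-one | C=C1CCC(=O)C(C)(C)[C@H]1CC/C(C)=C/CO[Si](c2ccccc2)(c2ccccc2)C(C)(C)C | intermediate
15 | (1R,3S)-3-[(3E)-5-[(tert-butyldiphenylsilyl)oxy]-3-methylpent-3-en-1-yl]-2,2-dimethyl-4-methylidenecyclohexan-1-ol | C=C1CC[C@@H](O)C(C)(C)[C@H]1CC/C(C)=C/CO[Si](c2ccccc2)(c2ccccc2)C(C)(C)C | intermediate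
16 | (1R,3S)-3-[(3E)-5-hydroxy-3-methylpent-3-en-1-yl]-2,2-dimethyl-4-methylidenecyclohexan-1-ol | C=C1CC[C@@H](O)C(C)(C)[C@H]1CC/C(C)=C/CO | intermediate
17 | isofraxidin, 7-hydroxy-6,8-dimethoxy-2H-chromen-2-one | COc1cc2ccc(=O)oc2c(OC)c1O | starting material
18 | 7-{[(2E)-5-[(1S,3R)-3-hydroxy-2,2-dimethyl-6-methylidenecyclohexyl]-3-methylpent-2-en-1-yl]oxy}-6,8-dimethoxy-2H-chromen-2-one | C=C1CC[C@@H](O)C(C)(C)[C@H]1CC/C(C)=C/COc1c(OC)cc2ccc(=O)oc2c1OC | target

**Step count and risks**

Total step count: 12. Longest linear sequence: 12 steps (from geraniol).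

Steps most likely to fail:

1. Step 9 (proposed new method). What may go wrong:
 - the open-chain radical is oxidised by copper before it cyclises, giving the acyclic vinyl ketone;
 - 1,5-hydrogen transfer from the allylic C3–H to the C5 radical, eroding C3 and giving chain products;
 - 7-endo closure;
 - a second cyclisation of the ring-closed radical onto the side-chain alkene.

 Fallback (known chemistry, sets out from 11 and returns at 14): 11 would be acetylated (Ac2O, DMAP, Et3N) to the cyclopropyl acetate F1. Tsuji–Wacker oxidation of the vinyl group (PdCl2 cat., CuCl, O2, DMF–H2O) should give the methyl ketone F2. Kinetic enolisation on the methyl side and triflation (KN(SiMe3)2, PhNTf2, THF, −78 °C) should give the enol triflate F3. i-Bu2AlH at −78 °C would remove the acetate to give the cyclopropanol enol triflate F4. Pd(OAc)2/XPhos with Cs2CO3 in toluene at 80 °C would then close C4–C5 by intramolecular ring-opening cross-coupling of the palladium homoenolate with the alkenyl triflate, giving 14.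

2. Step 8. What may go wrong: slow addition of the titanacyclopropane to the α-quaternary ester, and ligand exchange with the substrate's own vinyl group leading to intramolecular cyclopropanation.

 Fallback (sets out from 10 and returns at 11): the ester would be cleaved with KOSiMe3 in THF to the acid F5. MeLi (2.2 equiv, Et2O, 0 °C) should give the methyl ketone F6. LiN(i-Pr)2 and Me3SiCl at −78 °C would give the silyl enol ether F7, which can only form on the methyl side. Simmons–Smith cyclopropanation of this most electron-rich alkene (Et2Zn, CH2I2, CH2Cl2, 0 °C) should give the siloxycyclopropane F8, and K2CO3 in MeOH would release 11.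

3. Step 7. What may go wrong: a low branched-to-linear ratio or low enantioselectivity with the bulky tetrasubstituted ketene acetal, or the opposite sense of induction.

 Fallback (sets out from 7 and returns at 10): 7 would be acylated with isobutyryl chloride (pyridine, DMAP) to the allylic isobutyrate F9. Ireland–Claisen rearrangement (LiN(i-Pr)2, Me3SiCl, THF, −78 to 60 °C, acidic work-up) would form the C2–C3 bond and the vinyl group, giving the racemic acid F10. Me3SiCHN2 in MeOH–toluene would give the racemic methyl ester F11. Preparative chromatography on a chiral stationary phase would then separate 10 from its mirror image F12.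

Further compounds
F1 | step 9 | 1-[(3S,6E)-8-[(tert-butyldiphenylsilyl)oxy]-3-ethenyl-2,6-dimethyloct-6-en-2-yl]cyclopropyl acetate | CC(=O)OC1(CC1)C(C)(C)[C@H](C=C)CC/C(C)=C/CO[Si](c1ccccc1)(c1ccccc1)C(C)(C)C
F2 | step 9 | 1-[(3R,6E)-3-acetyl-8-[(tert-butyldiphenylsilyl)oxy]-2,6-dimethyloct-6-en-2-yl]cyclopropyl acetate | CC(=O)OC1(CC1)C(C)(C)[C@H](C(C)=O)CC/C(C)=C/CO[Si](c1ccccc1)(c1ccccc1)C(C)(C)C
F3 | step 9 | 1-[(3R,6E)-8-[(tert-butyldiphenylsilyl)oxy]-2,6-dimethyl-3-{1-[(trifluoromethanesulfonyl)oxy]ethenyl}oct-6-en-2-yl]cyclopropyl acetate | CC(=O)OC1(CC1)C(C)(C)[C@H](C(=C)OS(=O)(=O)C(F)(F)F)CC/C(C)=C/CO[Si](c1ccccc1)(c1ccccc1)C(C)(C)C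
F4 | step 9 | (3R,6E)-8-[(tert-butyldiphenylsilyl)oxy]-3-[2-(1-hydroxycyclopropyl)propan-2-yl]-6-methylocta-1,6-dien-2-yl trifluoromethanesulfonate | OC1(CC1)C(C)(C)[C@H](C(=C)OS(=O)(=O)C(F)(F)F)CC/C(C)=C/CO[Si](c1ccccc1)(c1ccccc1)C(C)(C)C
F5 | step 8 | (3S,6E)-8-[(tert-butyldiphenylsilyl)oxy]-3-ethenyl-2,2,6-trimethyloct-6-enoic acid | OC(=O)C(C)(C)[C@H](C=C)CC/C(C)=C/CO[Si](c1ccccc1)(c1ccccc1)C(C)(C)C
F6 | step 8 | (4S,7E)-9-[(tert-butyldiphenylsilyl)oxy]-4-ethenyl-3,3,7-trimethylnon-7-en-2-one | CC(=O)C(C)(C)[C@H](C=C)CC/C(C)=C/CO[Si](c1ccccc1)(c1ccccc1)C(C)(C)C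
F7 | step 8 | {[(4S,7E)-9-[(tert-butyldiphenylsilyl)oxy]-4-ethenyl-3,3,7-trimethylnona-1,7-dien-2-yl]oxy}trimethylsilane | C=C(O[Si](C)(C)C)C(C)(C)[C@H](C=C)CC/C(C)=C/CO[Si](c1ccccc1)(c1ccccc1)C(C)(C)C
F8 | step 8 | 1-[(3S,6E)-8-[(tert-butyldiphenylsilyl)oxy]-3-ethenyl-2,6-dimethyloct-6-en-2-yl]cyclopropyl trimethylsilyl ether | C[Si](C)(C)OC1(CC1)C(C)(C)[C@H](C=C)CC/C(C)=C/CO[Si](c1ccccc1)(c1ccccc1)C(C)(C)C
F9 | step 7 | (2E,6E)-8-[(tert-butyldiphenylsilyl)oxy]-6-methylocta-2,6-dien-1-yl 2-methylpropanoate | CC(C)C(=O)OC/C=C/CC/C(C)=C/CO[Si](c1ccccc1)(c1ccccc1)C(C)(C)C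
F10 | step 7 | (6E)-8-[(tert-butyldiphenylsilyl)oxy]-3-ethenyl-2,2,6-trimethyloct-6-enoic acid (racemic) | OC(=O)C(C)(C)C(C=C)CC/C(C)=C/CO[Si](c1ccccc1)(c1ccccc1)C(C)(C)C
F11 | step 7 | methyl (6E)-8-[(tert-butyldiphenylsilyl)oxy]-3-ethenyl-2,2,6-trimethyloct-6-enoate (racemic) | COC(=O)C(C)(C)C(C=C)CC/C(C)=C/CO[Si](c1ccccc1)(c1ccccc1)C(C)(C)C
F12 | step 7 | methyl (3R,6E)-8-[(tert-butyldiphenylsilyl)oxy]-3-ethenyl-2,2,6-trimethyloct-6-enoate (unwanted enantiomer) | COC(=O)C(C)(C)[C@@H](C=C)CC/C(C)=C/CO[Si](c1ccccc1)(c1ccccc1)C(C)(C)C
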